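**Plan**
- Feature: in the pyranone ring, C2 (bonded to O1) and the C3 methylene next to the C4 ketone form a β-oxy ketone, the pattern of an aldol. The benzene ring has its C5 and C8 oxygens para to each other around C4a (acyl) and C8a (O1), the pattern of a 2-acyl-1,4-benzoquinone that has added its own side-chain hydroxyl.
- Cuts, in retrosynthetic order: O1–C8a (alcohol addition to the quinone), C2–C3 (asymmetric Mukaiyama aldol), then the C12–C13 bond of the C18 enal (acetylide alkylation).
- Forward: the chain is built from 12-bromododecan-1-ol and 1-hexyne and oxidised to the Z-enal. The aldol joins it to the 2,5-dimethoxyphenyl ketone. The arene is then oxidised to the quinone and the pyranone ring, the only ring formed, closes last.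
- Stereochemistry: the Z alkene comes from Lindlar semi-hydrogenation. The single stereocentre (C2, R) comes from the chiral boron Lewis acid in the aldol and is carried through with its C–O bond intact.

Key step: step 7

Remark on the chemistry (assumption): the catalyst made from the (S)-amino acid is taken to expose the re face of a bound aldehyde, as the accepted model for this catalyst family states. The (R)-tryptophan catalyst is therefore specified. The configuration of 12 is to be checked by MTPA-ester analysis before it is carried on, with the antipodal catalyst as the only change if the sense proves opposite.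

Step 1
Reactants: 1 12-bromododecan-1-ol
Product: 2 2-[(12-bromododecyl)oxy]oxane
Conditions: 3,4-dihydro-2H-pyran, PPTS (cat.), CH2Cl2, rt
Reagents that add atoms: 3,4-dihydro-2H-pyran, C1=COCCC1
Why: Acid-catalysed addition of the alcohol to the enol ether (tetrahydropyranylation) masks the hydroxyl so that the acetylide of step 2 is not quenched.

Step 2
Reactants: 2 2-[(12-bromododecyl)oxy]oxane; 3 1-hexyne
Product: 5 2-(octadec-13-yn-1-yloxy)oxane, via hex-1-ynyllithium 4 (not isolated)
Conditions: 3, n-BuLi, THF, −78 to 0 °C; then 2, DMPU, 0 °C to rt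
Reagents that add atoms: none
Why: SN2 alkylation of a lithium acetylide by an unhindered primary bromide in a dipolar cosolvent is a standard way to internal alkynes, and the acetal is inert to the base.

Step 3
Reactants: 5 2-(octadec-13-yn-1-yloxy)oxane
Product: 6 octadec-13-yn-1-ol
Conditions: p-TsOH·H2O (cat.), MeOH, rt
Reagents that add atoms: none
Why: Acid-catalysed transacetalisation to methanol removes the tetrahydropyranyl group and leaves the alkyne untouched.

Step 4
Reactants: 6 octadec-13-yn-1-ol
Product: 7 (13Z)-octadec-13-en-1-ol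
Conditions: H2 (1 atm), Pd/CaCO3 poisoned with Pb(OAc)2, quinoline, hexane, rt, stopped at one equivalent of H2
Reagents that add atoms: none
Why: Lindlar semi-hydrogenation delivers both hydrogens to the same face of the alkyne on the poisoned palladium surface, which should give the Z alkene and stop there.

Step 5
Reactants: 7 (13Z)-octadec-13-en-1-ol
Product: 8 (13Z)-octadec-13-enal
Conditions: TEMPO (10 mol%), PhI(OAc)2 (1.1 equiv), CH2Cl2, rt
Reagents that add atoms: none
Why: Oxoammonium (TEMPO) oxidation with PhI(OAc)2 as terminal oxidant takes a primary alcohol to the aldehyde without over-oxidation and does not touch the remote Z alkene.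

Step 6
Reactants: 9 1-(2,5-dimethoxyphenyl)ethanone (2',5'-dimethoxyacetophenone)
Product: 10 {[1-(2,5-dimethoxyphenyl)ethenyl]oxy}trimethylsilane
Conditions: LiN(iPr)2, THF, −78 °C; TMSCl, −78 °C to rt; non-aqueous work-up, distillation
Reagents that add atoms: chlorotrimethylsilane, C[Si](C)(C)Cl
Why: Deprotonation of the methyl ketone, which has only one enolisable side, and O-silylation of the lithium enolate is the routine silyl enol ether synthesis.

Step 7
Reactants: 8 (13Z)-octadec-13-enal; 10 {[1-(2,5-dimethoxyphenyl)ethenyl]oxy}trimethylsilane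
Product: 12 (3R,15Z)-1-(2,5-dimethoxyphenyl)-3-hydroxyicos-15-en-1-one, via aldol trimethylsilyl ether 11 (not isolated)
Conditions: (4R)-2-butyl-4-(1H-indol-3-ylmethyl)-3-tosyl-1,3,2-oxazaborolidin-5-one (20 mol%, preformed from N-tosyl-(R)-tryptophan and n-BuB(OH)2), EtCN, −78 °C; then 1 M HCl, THF, 0 °C
Reagents that add atoms: none
Why: The aldehyde oxygen binds to boron anti to the alkyl chain, the indole of the catalyst stacks over one face of the activated carbonyl, and the silyl enol ether attacks the open face through an acyclic transition state; transfer of the trimethylsilyl group to the aldolate oxygen releases the catalyst and gives silyl ether 11, which the acidic work-up cleaves to 12. The closest known reaction type is the Mukaiyama aldol addition of trimethylsilyl enol ethers of aryl methyl ketones to unbranched aliphatic aldehydes catalysed by B-alkyl oxazaborolidinones derived from N-sulfonyl amino acids. No ring is closed; the step forms only the C2–C3 bond of the later pyranone. The one new stereocentre (C3 of 12, later C2 of the chromanone) is controlled by the catalyst alone: the (R)-tryptophan catalyst should expose the si face of the aldehyde, and si-face attack on an unbranched alkanal gives the 3R alcohol. The step needs enantioface selectivity only, because an acetate-type enol ether creates no second stereocentre, and chemoselectivity is secured because the aldehyde is the only electrophile that binds boron and the Z alkene is remote and unactivated.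

Step 8
Reactants: 12 (3R,15Z)-1-(2,5-dimethoxyphenyl)-3-hydroxyicos-15-en-1-one
Product: 13 2-[(3R,15Z)-3-hydroxyicos-15-enoyl]cyclohexa-2,5-diene-1,4-dione
Conditions: (NH4)2Ce(NO3)6 (2.5 equiv), MeCN/H2O 2:1, 0 °C, short reaction time; extractive work-up, used at once
Reagents that add atoms: water, O
Why: Oxidative demethylation of a 1,4-dimethoxyarene by tetravalent cerium proceeds by two one-electron oxidations with water attacking the methoxy-bearing carbons, and although the acyl group slows it, the para-dimethoxy ring should still react well before the isolated alkene or the secondary alcohol.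

Step 9
Reactants: 13 2-[(3R,15Z)-3-hydroxyicos-15-enoyl]cyclohexa-2,5-diene-1,4-dione
Product: 15 (2R)-2-[(12Z)-heptadec-12-en-1-yl]-2,3-dihydro-4H-chromene-4,5,8-trione, via ring-closed hydroquinone 14 (not isolated)
Conditions: Zn(OTf)2 (20 mol%), DDQ (1.1 equiv), 4 Å molecular sieves, CH2Cl2, 0 °C to rt
Reagents that add atoms: none
Why: Lewis-acid-promoted conjugate (oxa-Michael) addition of an alcohol to a quinone, here a 6-endo-trig closure onto the quinone carbon next to the zinc-chelated acyl group, gives hydroquinone 14 after enolisation, and DDQ oxidises 14 at once to the quinone so that no starting quinone is spent as oxidant, while the C2–O bond is never broken and the configuration is retained.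

Step 10
Reactants: 15 (2R)-2-[(12Z)-heptadec-12-en-1-yl]-2,3-dihydro-4H-chromene-4,5,8-trione
Product: 14 (2R)-2-[(12Z)-heptadec-12-en-1-yl]-5,8-dihydroxy-2,3-dihydro-4H-chromen-4-one
Conditions: Na2S2O4 (aq., excess), EtOAc/H2O, rt, under argon
Reagents that add atoms: none
Why: Dithionite reduction of a quinone to its hydroquinone is fast in a two-phase system and should leave the aryl ketone, the alkene and the stereocentre untouched.

**Compound list**
1 | 12-bromododecan-1-ol | OCCCCCCCCCCCCBr | starting material
2 | 2-[(12-bromododecyl)oxy]oxane | BrCCCCCCCCCCCCOC1CCCCO1 | intermediate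
3 | 1-hexyne | CCCCC#C | starting material
4 | hex-1-ynyllithium | CCCCC#C[Li] | intermediate
5 | 2-(octadec-13-yn-1-yloxy)oxane | CCCCC#CCCCCCCCCCCCCOC1CCCCO1 | intermediate
6 | octadec-13-yn-1-ol | CCCCC#CCCCCCCCCCCCCO | intermediate
7 | (13Z)-octadec-13-en-1-ol | CCCC/C=C\CCCCCCCCCCCCO | intermediate
8 | (13Z)-octadec-13-enal | CCCC/C=C\CCCCCCCCCCCC=O | intermediate
9 | 1-(2,5-dimethoxyphenyl)ethanone | CC(=O)c1cc(OC)ccc1OC | starting material
10 | {[1-(2,5-dimethoxyphenyl)ethenyl]oxy}trimethylsilane | C=C(O[Si](C)(C)C)c1cc(OC)ccc1OC | intermediate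
11 | (3R,15Z)-1-(2,5-dimethoxyphenyl)-3-(trimethylsilyloxy)icos-15-en-1-one | CCCC/C=C\CCCCCCCCCCC[C@@H](O[Si](C)(C)C)CC(=O)c1cc(OC)ccc1OC | intermediate
12 | (3R,15Z)-1-(2,5-dimethoxyphenyl)-3-hydroxyicos-15-en-1-one | CCCC/C=C\CCCCCCCCCCC[C@@H](O)CC(=O)c1cc(OC)ccc1OC | intermediate
13 | 2-[(3R,15Z)-3-hydroxyicos-15-enoyl]cyclohexa-2,5-diene-1,4-dione | CCCC/C=C\CCCCCCCCCCC[C@@H](O)CC(=O)C1=CC(=O)C=CC1=O | intermediate
14 | (2R)-2-[(12Z)-heptadec-12-en-1-yl]-5,8-dihydroxy-2,3-dihydro-4H-chromen-4-one | CCCC/C=C\CCCCCCCCCCC[C@@H]1CC(=O)c2c(O)ccc(O)c2O1 | target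
15 | (2R)-2-[(12Z)-heptadec-12-en-1-yl]-2,3-dihydro-4H-chromene-4,5,8-trione | CCCC/C=C\CCCCCCCCCCC[C@@H]1CC(=O)C2=C(O1)C(=O)C=CC2=O | intermediate

**Step count**
Total steps: 10. Longest linear sequence: 9 (steps 1 to 5, then 7 to 10).

**Steps most likely to fail**

1. Step 9. The ring closure may be slower than decomposition of the very electrophilic acylquinone. Reversible hemiketal formation at the quinone carbonyl may hold the material back. The β-hydroxy ketone may dehydrate under the Lewis acid. At the trione stage, β-elimination of the ring oxygen and re-closure would erode the enantiomeric purity.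
Fallback: this sets out from aldehyde 8 and returns at trione 15, with the ring oxygen placed on the arene beforehand as a methoxy leaving group. Commercial 1,2,4-trimethoxybenzene is lithiated between its 2- and 4-methoxy groups (n-BuLi, THF, 0 °C) and acylated with N-methoxy-N-methylacetamide to give 1-(2,3,6-trimethoxyphenyl)ethanone F1. LiN(iPr)2 and TMSCl convert it into trimethyl{[1-(2,3,6-trimethoxyphenyl)ethenyl]oxy}silane F2. The boron-catalysed aldol of step 7 with 8 should then give, through (3R,15Z)-1-(2,3,6-trimethoxyphenyl)-3-(trimethylsilyloxy)icos-15-en-1-one F3, the alcohol (3R,15Z)-3-hydroxy-1-(2,3,6-trimethoxyphenyl)icos-15-en-1-one F4. (NH4)2Ce(NO3)6 oxidises the para-related 3- and 6-methoxy groups and should give 2-[(3R,15Z)-3-hydroxyicos-15-enoyl]-3-methoxycyclohexa-2,5-diene-1,4-dione F5, in which the remaining methoxy group is a vinylogous ester. Catalytic camphorsulfonic acid with 4 Å molecular sieves in CH2Cl2 should then bring about intramolecular alkoxy exchange (addition–elimination with loss of methanol) to 15 directly, with no change of oxidation level. Step 10 follows unchanged.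

2. Step 7. Enantioface discrimination may be insufficient or turnover slow, because the ortho-methoxy group of the enol ether can compete for boron and a silyl-cation-catalysed racemic background reaction can intervene.
Fallback: this sets out from aldehyde 8 and returns at aldol 12, with the stereocentre taken from a resolved epoxide. Corey–Chaykovsky methylenation of 8 (trimethylsulfonium iodide, n-BuLi, THF, 0 °C) gives racemic 2-[(12Z)-heptadec-12-en-1-yl]oxirane F6. Jacobsen hydrolytic kinetic resolution follows, using the (R,R)-configured [N,N'-bis(3,5-di-tert-butylsalicylidene)cyclohexane-1,2-diaminato]cobalt acetate (trivalent cobalt, C38H55CoN2O4, 0.5 mol%) and 0.55 equiv of water. By the usual sense of this catalyst it should leave (2R)-2-[(12Z)-heptadec-12-en-1-yl]oxirane F7. Separately, 2,5-dimethoxybenzaldehyde and propane-1,3-dithiol (BF3·OEt2, CH2Cl2) give 2-(2,5-dimethoxyphenyl)-1,3-dithiane F8. Its 2-lithio derivative (n-BuLi, THF, −30 °C) opens F7 at the terminal carbon to give (2R,14Z)-1-[2-(2,5-dimethoxyphenyl)-1,3-dithian-2-yl]nonadec-14-en-2-ol F9. Hydrolysis of the dithiane (MeI, CaCO3, MeCN/H2O, 40 °C) should give 12 with the carbinol C–O bond untouched.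

3. Step 8. Oxidation of the acyl-deactivated ring may be incomplete or unselective, with ring nitration or attack on the alcohol on prolonged exposure, and the acylquinone may hydrate in the aqueous medium.
Fallback: this sets out from 12 and returns at acylquinone 13, with oxidation of a para-methoxyphenol in place of the dimethoxyarene. BCl3 (CH2Cl2, −78 to 0 °C) removes only the methyl group ortho to the ketone, by chelation, and should give (3R,15Z)-3-hydroxy-1-(2-hydroxy-5-methoxyphenyl)icos-15-en-1-one F10. PhI(OCOCF3)2 in MeCN/H2O at 0 °C then oxidises the para-methoxyphenol to the quinone 13 with loss of methanol.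

**Further compounds**
F1 | step 9 | 1-(2,3,6-trimethoxyphenyl)ethanone | CC(=O)c1c(OC)ccc(OC)c1OC
F2 | step 9 | trimethyl{[1-(2,3,6-trimethoxyphenyl)ethenyl]oxy}silane | C=C(O[Si](C)(C)C)c1c(OC)ccc(OC)c1OC
F3 | step 9 | (3R,15Z)-1-(2,3,6-trimethoxyphenyl)-3-(trimethylsilyloxy)icos-15-en-1-one | CCCC/C=C\CCCCCCCCCCC[C@@H](O[Si](C)(C)C)CC(=O)c1c(OC)ccc(OC)c1OC
F4 | step 9 | (3R,15Z)-3-hydroxy-1-(2,3,6-trimethoxyphenyl)icos-15-en-1-one | CCCC/C=C\CCCCCCCCCCC[C@@H](O)CC(=O)c1c(OC)ccc(OC)c1OC
F5 | step 9 | 2-[(3R,15Z)-3-hydroxyicos-15-enoyl]-3-methoxycyclohexa-2,5-diene-1,4-dione | CCCC/C=C\CCCCCCCCCCC[C@@H](O)CC(=O)C1=C(OC)C(=O)C=CC1=O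
F6 | step 7 | 2-[(12Z)-heptadec-12-en-1-yl]oxirane (racemic) | CCCC/C=C\CCCCCCCCCCCC1CO1
F7 | step 7 | (2R)-2-[(12Z)-heptadec-12-en-1-yl]oxirane | CCCC/C=C\CCCCCCCCCCC[C@@H]1CO1
F8 | step 7 | 2-(2,5-dimethoxyphenyl)-1,3-dithiane | COc1ccc(OC)c(c1)C1SCCCS1
F9 | step 7 | (2R,14Z)-1-[2-(2,5-dimethoxyphenyl)-1,3-dithian-2-yl]nonadec-14-en-2-ol | CCCC/C=C\CCCCCCCCCCC[C@@H](O)CC1(SCCCS1)c1cc(OC)ccc1OC
F10 | step 8 | (3R,15Z)-3-hydroxy-1-(2-hydroxy-5-methoxyphenyl)icos-15-en-1-one | CCCC/C=C\CCCCCCCCCCC[C@@H](O)CC(=O)c1cc(OC)ccc1O
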